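## Analysis of the target

Selaginellin A is built on one central benzene, ring A, with four contiguous substituents. C1 carries a methyl group, C2 a (4-hydroxyphenyl)ethynyl group, C3 the diarylmethylene carbon of a quinone methide and C4 a 4-hydroxyphenyl group; C5 and C6 are unsubstituted CH. The methide carbon on C3 is doubly bonded to a cyclohexa-2,5-dienone ring and singly bonded to a phenyl group, so it carries three different aryl-derived groups. There is no stereogenic centre and, because the quinoid ring is symmetric, no configured double bond; hindered rotation about the bond from C3 to the methide carbon is not specified in the target. The sensitive groups are the electrophilic quinone methide, the two free phenols and the diarylalkyne, which must survive acid, boron halide and neighbouring alkoxide or cation centres. The difficulty is steric and regiochemical: C2 and C3 each sit between two ortho substituents, so cross-coupling at either position of a preformed arene is crowded, and the three aryl groups on the methide carbon must arrive one at a time. The plan rests on two features of ring A. C2 and C3 bear adjacent carbon substituents that a CH2–O–C(=O) bridge can join into a fused five-membered lactone. The C5–C6 edge is plain CH=CH and therefore corresponds to acetylene, so ring A is the formal trimer of two tethered alkynes and acetylene.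

## Retrosynthetic reasoning

**16 from carbinol 15.** The exocyclic C=C of the quinone methide and the three phenolic O–H bonds of selaginellin A (16) are taken back to the tertiary triarylcarbinol 15 with three aryl methyl ethers. The quinone methide is the least robust group, so it is unveiled last. Cleaving three O–CH3 bonds and ionising the C–OH bond are both Lewis-acid processes and can be asked of one reagent. The forward step must demethylate three times and dehydrate without letting the triarylmethyl cation attack the alkyne or the aryl ring on C4.

**15 from ketone 12 and 4-bromoanisole (13).** The bond from the carbinol carbon to the future quinoid ring is cut, giving diaryl ketone 12 and aryllithium 14 made from 13. Cutting here leaves phenyl to be installed earlier, so the three aryl groups on this carbon arrive in turn: ring A by construction, phenyl second, the anisyl ring last. The forward addition must succeed at a ketone flanked by two ortho groups; the linear alkyne is the least hindering neighbour available.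

**12 from terminal alkyne 10 and 4-iodoanisole (11).** The C(sp)–C(aryl) bond on the far side of the triple bond is cut. This puts the cross-coupling at the unhindered alkyne terminus and not at C2 of ring A, which lies between the methyl group and the benzoyl group.

**10 from keto aldehyde 9.** The triple bond is taken back to an aldehyde on C2 by one-carbon homologation. The C2 substituent is thus grown outward from a carbon already on the ring. The forward reaction must distinguish the aldehyde from the diaryl ketone; a diazophosphonate under mild carbonate conditions should do so on steric and electronic grounds.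

**9 from hydroxy ketone 8, and 8 from lactone 5 and phenyllithium (6).** The aldehyde is taken back to the primary benzylic alcohol 8. Cutting the C(=O)–phenyl bond then reunites the alcohol oxygen and the acyl carbon as lactone 5. The lactone carbonyl on C3 is at the acid oxidation level and accepts exactly one aryl nucleophile, because the tetrahedral adduct is held as the lactolate of 7. The CH2–O carbon on C2 is released as the alcohol that becomes the aldehyde. The two adjacent carbon substituents are differentiated without a protecting group.

**5 from diyne ester 3 and acetylene (4).** Three bonds of ring A are cut at once: C2–C3, C4–C5 and C6–C1. C5 and C6 come from 4; C3 and C4 are the triple bond of the arylpropiolate, and C1 and C2 the triple bond of the butynyl group. The ester between them becomes the lactone. This builds ring A in one step at the aromatic oxidation level, and the tether dictates that methyl ends on C1 and the aryl group on C4. The forward reaction must favour crossed trimerisation over self-reaction of 3 or of 4.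

**3 from acid 1 and alcohol 2.** The ester C–O bond is cut to two commercial alkynes. A plain acylation leaves all the risk of the route in the cyclotrimerisation.

## Alternatives that were turned down

**Alternative 1:** Ring A is taken back to a cyclohexenone by cutting C3–C4 and C1=C6. This leads to methyl 3-oxopentanoate (A1) and 4-methoxycinnamaldehyde (A2).
- Forward key step: a secondary amine activates A2 as its iminium ion, the doubly activated methylene of A1 adds to the β-carbon (C3–C4), and the ethyl-ketone α-carbon condenses with the freed aldehyde (C1=C6). The product is cyclohexenone A3, rac-methyl trans-6-(4-methoxyphenyl)-3-methyl-2-oxocyclohex-3-ene-1-carboxylate. Dehydrogenation would give salicylate A4, methyl 2-hydroxy-6-(4-methoxyphenyl)-3-methylbenzoate, whose phenol on C2 becomes the alkyne through a triflate and whose ester on C3 becomes the triaryl carbon.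
- For it: A1 and A2 are bulk chemicals, the ring is made without a transition metal or a gas, and the step count to the target is about the same. On cost of materials it is the stronger plan.
- Against it: the two stereocentres of A3 are erased again and an extra oxidation is needed. The aldol closure must occur at the less acidic ethyl-ketone carbon, in competition with retro-Michael reaction. The C2 alkyne must be introduced by cross-coupling at a triflate flanked by methyl and ester. The ester of a 2,6-disubstituted benzoate must then accept exactly one aryllithium, with nothing to stop at the ketone.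
- Comparison: the chosen strategy gives up the cheap materials. In exchange ring A is formed aromatic with its regiochemistry locked by the tether, the lactone stops cleanly at mono-addition, and the alkyne is grown from an aldehyde on C2 instead of being coupled into a crowded position.

**Alternative 2:** Ring A is cut at C1–C2 and C3–C4 with a two-atom bridge added back across C1 and C4. This leads to pyrone A5, 6-(4-methoxyphenyl)-3-methyl-2H-pyran-2-one, and diynone A6, 5-(4-methoxyphenyl)-1-phenylpenta-2,4-diyn-1-one.
- Forward key step: the diene of A5 adds thermally across the ketone-activated triple bond of A6, and the bicyclic adduct loses its bridge by decarboxylative cycloreversion. The product A7, [6-(4-methoxyphenyl)-2-[(4-methoxyphenyl)ethynyl]-3-methylphenyl](phenyl)methanone, is the same compound as 12.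
- For it: it is the most convergent plan. A7 is two steps from the target, whereas the chosen route needs four further steps after ring formation to reach the same ketone. The electronic bias is also in the right sense, since the nucleophilic pyrone terminus C3 should bond to the β-carbon of the ynone.
- Against it: nothing in the structure enforces that orientation. Both new bonds form at fully substituted termini of a pyrone with aromatic character, so temperatures well above 150 °C are to be expected. A6 has a second, competing triple bond and is unlikely to tolerate such heating without polymerisation or addition at the wrong alkyne. A regioisomer would be hard to separate from A7. A5 and A6 each need several steps, so only the longest linear sequence is shorter, not the total.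
- Comparison: on convergence this alternative is stronger. The chosen strategy offers a ring closure under mild conditions whose regiochemistry is a structural necessity, from two commercial pieces and a gas.

**Alternative 3:** Only the C5–C6 bond of a dihydro ring A is cut. This leads to the butenolide triene A8, 3-[1-(4-methoxyphenyl)ethenyl]-4-(prop-1-en-2-yl)furan-2(5H)-one.
- Forward key step: heating A8 brings about disrotatory 6π electrocyclisation of the triene made of the arylvinyl group, the ring alkene and the isopropenyl group. The product is cyclohexadiene A9, 7-(4-methoxyphenyl)-4-methyl-5,6-dihydroisobenzofuran-1(3H)-one; dehydrogenation of A9 would give phthalide 5.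
- For it: the closure is unimolecular, so there is no cross- versus self-reaction to manage and no gas to handle. The central alkene is held cis by the lactone, and both termini are CH2, so no stereochemical issue arises. On chemoselectivity of the ring-forming step it is at least as good as the chosen plan.
- Against it: A8 must be assembled by two successive regioselective cross-couplings on a dihalobutenolide, with alkenyl partners that polymerise easily. The wide exocyclic angles of the five-membered ring hold the triene termini apart, and the internal aryl and methyl groups twist the triene out of its reactive geometry. Forcing temperatures and competing hydrogen shifts are therefore likely, and a separate oxidation is needed.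
- Comparison: it reaches 5 in about four steps and at the wrong oxidation level. The chosen cyclotrimerisation reaches 5 in two steps from commercial materials, already aromatic.

Key step: step 2

Remark on the chemistry: hydroxy ketone 8 and lactol 7 are ring–chain tautomers; 8 is written as the isolated form, and whichever tautomer predominates, step 4 proceeds through the open form.

Remark on the chemistry: compounds 7 and 15 are racemic; their single stereocentres disappear again in later steps.

## Route

Step 1
Reactants: 1 3-(4-methoxyphenyl)propiolic acid; 2 but-2-yn-1-ol
Product: 3 but-2-yn-1-yl 3-(4-methoxyphenyl)propiolate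
Conditions: DCC, DMAP (cat.), CH2Cl2, 0 °C to rt
Reagents that add atoms: none
Why: Steglich esterification; the acylpyridinium formed from the O-acylisourea should be intercepted by the unhindered primary alcohol faster than the arylpropiolic acid can self-condense at 0 °C, and neither triple bond is touched.

Step 2
Reactants: 3 but-2-yn-1-yl 3-(4-methoxyphenyl)propiolate; 4 acetylene
Product: 5 7-(4-methoxyphenyl)-4-methylisobenzofuran-1(3H)-one
Conditions: RhCl(PPh3)3 (5 mol%), acetylene (1 atm), toluene, 40–60 °C, slow addition of 3
Reagents that add atoms: none
Why: Loss of one phosphine from RhCl(PPh3)3 gives a monovalent rhodium fragment that binds both alkynes of 3; oxidative cyclisation joins the two alkyne carbons next to the tether (C2–C3) and gives a rhodacyclopentadiene of trivalent rhodium fused to the five-membered lactone. Acetylene then coordinates and inserts into a Rh–C bond, and reductive elimination forms C4–C5 and C6–C1, releasing the arene and the monovalent catalyst. The closest known reaction type is the RhCl(PPh3)3-catalysed crossed [2+2+2] cyclotrimerisation of heteroatom-tethered 1,6-diynes with acetylene or monoalkynes, which gives phthalans, isoindolines and phthalides. The lactone ring closes by metal-templated C–C coupling of the two tethered alkynes in the bicyclic metallacycle; ring A closes by the formal [2+2+2] assembly of three alkynes on one metal. No stereocentre is formed. The step needs chemoselectivity for cross- over self-trimerisation: both alkynes of 3 are internal, with a methyl or an aryl terminus, so 3 is a poor third partner for its own metallacycle, while acetylene at saturation inserts quickly and slow addition keeps 3 dilute. Regiochemistry needs no control, because the tether fixes which carbons form C2–C3 and acetylene is symmetric, so methyl must end on C1 and the aryl group on C4. The ester has to rotate out of its preferred s-trans form to chelate the metal, which is why gentle heating is planned.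

Step 3
Reactants: 5 7-(4-methoxyphenyl)-4-methylisobenzofuran-1(3H)-one; 6 phenyllithium
Product: 8 [2-(hydroxymethyl)-6-(4-methoxyphenyl)-3-methylphenyl](phenyl)methanone, via lactol 7 (not isolated)
Conditions: PhLi (1.1 equiv), THF, −78 °C; then H2O at −78 °C
Reagents that add atoms: none
Why: Addition of an aryllithium to a phthalide; at −78 °C the tetrahedral adduct should persist as the lithium salt of lactol 7 and release the ketone only on the cold quench, so a second addition is avoided. The aryl methyl ether and the benzylic methyl group are inert under these conditions.

Step 4
Reactants: 8 [2-(hydroxymethyl)-6-(4-methoxyphenyl)-3-methylphenyl](phenyl)methanone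
Product: 9 2-benzoyl-3-(4-methoxyphenyl)-6-methylbenzaldehyde
Conditions: Dess–Martin periodinane, pyridine, CH2Cl2, 0 °C to rt
Reagents that add atoms: none
Why: Dess–Martin oxidation of a primary benzylic alcohol to the aldehyde; the diaryl ketone and the aryl ether are untouched, and pyridine buffers the acetic acid so that the lactol tautomer is not dehydrated to an isobenzofuran.

Step 5
Reactants: 9 2-benzoyl-3-(4-methoxyphenyl)-6-methylbenzaldehyde
Product: 10 [2-ethynyl-6-(4-methoxyphenyl)-3-methylphenyl](phenyl)methanone
Conditions: dimethyl (1-diazo-2-oxopropyl)phosphonate, K2CO3, MeOH/THF, 0 °C to rt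
Reagents that add atoms: dimethyl (1-diazo-2-oxopropyl)phosphonate, COP(=O)(OC)C(=[N+]=[N-])C(C)=O
Why: Ohira–Bestmann (Seyferth–Gilbert) homologation; methanolysis of the reagent gives the diazomethylphosphonate anion, which adds to the aldehyde, expels dimethyl phosphate and loses N2 to an alkylidene carbene that gives the terminal alkyne by 1,2-hydrogen shift. The di-ortho-substituted diaryl ketone is far less electrophilic and should not compete under carbonate in methanol.

Step 6
Reactants: 10 [2-ethynyl-6-(4-methoxyphenyl)-3-methylphenyl](phenyl)methanone; 11 4-iodoanisole
Product: 12 [6-(4-methoxyphenyl)-2-[(4-methoxyphenyl)ethynyl]-3-methylphenyl](phenyl)methanone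
Conditions: PdCl2(PPh3)2 (3 mol%), CuI (5 mol%), Et3N, THF, rt to 40 °C
Reagents that add atoms: none
Why: Sonogashira coupling; the aryl iodide adds oxidatively to zerovalent palladium, the copper acetylide of 10 transmetallates, and reductive elimination forms the C(sp)–C(aryl) bond. The coupling takes place at the unhindered alkyne terminus, away from crowded ring A, and the ketone is inert.

Step 7
Reactants: 12 [6-(4-methoxyphenyl)-2-[(4-methoxyphenyl)ethynyl]-3-methylphenyl](phenyl)methanone; 13 4-bromoanisole
Product: 15 [6-(4-methoxyphenyl)-2-[(4-methoxyphenyl)ethynyl]-3-methylphenyl](4-methoxyphenyl)(phenyl)methanol (racemic), via 4-methoxyphenyllithium 14 (not isolated)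
Conditions: 13, n-BuLi, THF, −78 °C; then 12, −78 to −30 °C; then H2O
Reagents that add atoms: none
Why: Bromine–lithium exchange gives aryllithium 14, which adds 1,2 to the non-enolisable diaryl ketone; the linear alkynyl group is the least demanding ortho neighbour, and at low temperature neither carbolithiation of the alkyne nor cyclisation of the tertiary alkoxide onto it is expected. The carbinol carbon is formed as a racemate, which does not matter because it becomes the trigonal methide carbon in step 8.

Step 8
Reactants: 15 [6-(4-methoxyphenyl)-2-[(4-methoxyphenyl)ethynyl]-3-methylphenyl](4-methoxyphenyl)(phenyl)methanol (racemic)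
Product: 16 selaginellin A, 4-[[6-(4-hydroxyphenyl)-2-[(4-hydroxyphenyl)ethynyl]-3-methylphenyl](phenyl)methylidene]cyclohexa-2,5-dien-1-one
Conditions: BBr3 (excess), CH2Cl2, −78 to 0 °C; then H2O
Reagents that add atoms: none
Why: Lewis-acid cleavage of the three aryl methyl ethers by BBr3, with ionisation of the tertiary carbinol to a triarylmethyl cation; on aqueous work-up the para-hydroxylated cation loses a proton and gives the quinone methide, a fuchsone-type dehydration. The cation is strongly stabilised and hindered, which should disfavour attack on the neighbouring ring or the alkyne at low temperature.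

## Compound list

1 | 3-(4-methoxyphenyl)propiolic acid | COc1ccc(C#CC(=O)O)cc1 | starting material
2 | but-2-yn-1-ol | CC#CCO | starting material
3 | but-2-yn-1-yl 3-(4-methoxyphenyl)propiolate | CC#CCOC(=O)C#Cc1ccc(OC)cc1 | intermediate
4 | acetylene | C#C | starting material
5 | 7-(4-methoxyphenyl)-4-methylisobenzofuran-1(3H)-one | Cc1ccc(-c2ccc(OC)cc2)c2c1COC2=O | intermediate
6 | phenyllithium (commercial solution) | [Li]c1ccccc1 | starting material
7 | 7-(4-methoxyphenyl)-4-methyl-1-phenyl-1,3-dihydroisobenzofuran-1-ol (racemic lactol, formed as its lithium salt) | Cc1ccc(-c2ccc(OC)cc2)c2c1COC2(O)c1ccccc1 | intermediate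
8 | [2-(hydroxymethyl)-6-(4-methoxyphenyl)-3-methylphenyl](phenyl)methanone | Cc1ccc(-c2ccc(OC)cc2)c(C(=O)c2ccccc2)c1CO | intermediate
9 | 2-benzoyl-3-(4-methoxyphenyl)-6-methylbenzaldehyde | Cc1ccc(-c2ccc(OC)cc2)c(C(=O)c2ccccc2)c1C=O | intermediate
10 | [2-ethynyl-6-(4-methoxyphenyl)-3-methylphenyl](phenyl)methanone | Cc1ccc(-c2ccc(OC)cc2)c(C(=O)c2ccccc2)c1C#C | intermediate
11 | 4-iodoanisole | COc1ccc(I)cc1 | starting material
12 | [6-(4-methoxyphenyl)-2-[(4-methoxyphenyl)ethynyl]-3-methylphenyl](phenyl)methanone | Cc1ccc(-c2ccc(OC)cc2)c(C(=O)c2ccccc2)c1C#Cc1ccc(OC)cc1 | intermediate
13 | 4-bromoanisole | COc1ccc(Br)cc1 | starting material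
14 | 4-methoxyphenyllithium | [Li]c1ccc(OC)cc1 | intermediate
15 | [6-(4-methoxyphenyl)-2-[(4-methoxyphenyl)ethynyl]-3-methylphenyl](4-methoxyphenyl)(phenyl)methanol (racemic) | Cc1ccc(-c2ccc(OC)cc2)c(C(O)(c2ccccc2)c2ccc(OC)cc2)c1C#Cc1ccc(OC)cc1 | intermediate
16 | selaginellin A | Cc1ccc(-c2ccc(O)cc2)c(C(=C2C=CC(=O)C=C2)c2ccccc2)c1C#Cc1ccc(O)cc1 | target

## Step count and least certain steps

Total step count: 8. Longest linear sequence: 8 steps (1 and 2 to 16); the route is linear, and the aryllithium 14 is made within step 7.

**Step 2 (key step).** Oxidative cyclisation of the doubly internal, ester-tethered diyne may be slow, because the ester prefers its s-trans form and both termini are substituted. At the modest temperature that an acetylene atmosphere allows, oligomerisation of acetylene and fouling of the rhodium catalyst could then outrun the crossed trimerisation. The fallback sets out from 3 and replaces the gas by ethynyltrimethylsilane, a liquid monoalkyne that can be used in defined excess and heated in a closed vessel (RhCl(PPh3)3, toluene, 80–100 °C). This should give the two regioisomeric silyl arenes 7-(4-methoxyphenyl)-4-methyl-6-(trimethylsilyl)isobenzofuran-1(3H)-one F1 and 7-(4-methoxyphenyl)-4-methyl-5-(trimethylsilyl)isobenzofuran-1(3H)-one F2. They need not be separated, since protodesilylation of the mixture (CF3CO2H, CH2Cl2, rt to 40 °C) converges on 5, where the route is rejoined.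

**Step 3.** The lithium lactolate may collapse to the keto alkoxide while phenyllithium is still present, leading to a second addition; if the temperature is kept low enough to prevent this, addition at the hindered carbonyl may be incomplete. The fallback sets out from 5 and moves the aryl addition to the aldehyde oxidation level, where over-addition is impossible. Reduction with i-Bu2AlH (toluene, −78 °C) should give the lactol 7-(4-methoxyphenyl)-4-methyl-1,3-dihydroisobenzofuran-1-ol F3. PhMgBr (excess, THF, 0 °C to rt) opens it through the hydroxy aldehyde to the diol [2-(hydroxymethyl)-6-(4-methoxyphenyl)-3-methylphenyl](phenyl)methanol F4. Swern oxidation of both hydroxyl groups ((COCl)2, DMSO, CH2Cl2, −78 °C, then Et3N) gives keto aldehyde 9 directly, so the route is rejoined at 9 without passing through 8.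

**Step 5.** Under carbonate in methanol, methoxide may add to the hindered aldehyde and the hemiacetal may transfer hydride to the neighbouring ketone, followed by lactonisation (a crossed Cannizzaro–Tishchenko pathway); this would consume the keto aldehyde before the slow addition of the phosphonate anion. The fallback sets out from 9 and builds the alkyne without alkoxide base and without a terminal alkyne. Ramirez dibromo-olefination (CBr4, PPh3, CH2Cl2, 0 °C) should give [2-(2,2-dibromoethenyl)-6-(4-methoxyphenyl)-3-methylphenyl](phenyl)methanone F5. Dehydrobromination with DBU (DMSO, rt) gives the bromoalkyne [2-(bromoethynyl)-6-(4-methoxyphenyl)-3-methylphenyl](phenyl)methanone F6. Suzuki–Miyaura coupling of F6 with 4-methoxyphenylboronic acid (Pd(PPh3)4, Cs2CO3, toluene/MeOH, rt to 50 °C) gives 12, so the route is rejoined at 12 without passing through 10.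

**Step 7.** Addition to the di-ortho-substituted ketone may be slow enough that warming is needed. The tertiary lithium alkoxide could then cyclise onto the neighbouring alkyne, or the aryllithium could add across the diarylalkyne. The fallback sets out from 10 and changes the order of events. The terminal alkyne is treated with at least two equivalents of 14 (THF, −78 to 0 °C): the first equivalent forms the lithium acetylide, which is inert to nucleophiles, and the second adds to the ketone. This gives [2-ethynyl-6-(4-methoxyphenyl)-3-methylphenyl](4-methoxyphenyl)(phenyl)methanol F7. Sonogashira coupling of F7 with 11 (PdCl2(PPh3)2, CuI, Et3N, THF, rt) returns to the route at 15.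

**Step 8.** The triarylmethyl cation persists in BBr3 and HBr for as long as the demethylation takes. Intramolecular Friedel–Crafts closure onto the aryl ring on C4, giving a 9,9-diarylfluorene skeleton, or addition of HBr to the electron-rich alkyne may therefore compete. The fallback sets out from 12 and separates demethylation from carbinol ionisation.
- BBr3 (CH2Cl2, −78 to 0 °C) is applied to the ketone, which cannot ionise, to give [6-(4-hydroxyphenyl)-2-[(4-hydroxyphenyl)ethynyl]-3-methylphenyl](phenyl)methanone F8.
- Silylation (TBSCl, imidazole, DMF) gives the bis-silyl ether [6-[4-[(tert-butyldimethylsilyl)oxy]phenyl]-2-[[4-[(tert-butyldimethylsilyl)oxy]phenyl]ethynyl]-3-methylphenyl](phenyl)methanone F9.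
- [4-[(tert-Butyldimethylsilyl)oxy]phenyl]lithium F10, made from commercial (4-bromophenoxy)(tert-butyl)dimethylsilane and n-BuLi (THF, −78 °C), adds to F9 to give the carbinol [6-[4-[(tert-butyldimethylsilyl)oxy]phenyl]-2-[[4-[(tert-butyldimethylsilyl)oxy]phenyl]ethynyl]-3-methylphenyl][4-[(tert-butyldimethylsilyl)oxy]phenyl](phenyl)methanol F11.
- Bu4NF (THF, 0 °C) followed by acetic acid removes the three silyl groups and dehydrates the 4-hydroxyphenyl carbinol to 16, the target, with no acid stronger than acetic acid in contact with the carbinol.

## Further compounds

F1 | step 2 | 7-(4-methoxyphenyl)-4-methyl-6-(trimethylsilyl)isobenzofuran-1(3H)-one | Cc1cc([Si](C)(C)C)c(-c2ccc(OC)cc2)c2c1COC2=O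
F2 | step 2 | 7-(4-methoxyphenyl)-4-methyl-5-(trimethylsilyl)isobenzofuran-1(3H)-one | Cc1c([Si](C)(C)C)cc(-c2ccc(OC)cc2)c2c1COC2=O
F3 | step 3 | 7-(4-methoxyphenyl)-4-methyl-1,3-dihydroisobenzofuran-1-ol (racemic) | Cc1ccc(-c2ccc(OC)cc2)c2c1COC2O
F4 | step 3 | [2-(hydroxymethyl)-6-(4-methoxyphenyl)-3-methylphenyl](phenyl)methanol (racemic) | Cc1ccc(-c2ccc(OC)cc2)c(C(O)c2ccccc2)c1CO
F5 | step 5 | [2-(2,2-dibromoethenyl)-6-(4-methoxyphenyl)-3-methylphenyl](phenyl)methanone | Cc1ccc(-c2ccc(OC)cc2)c(C(=O)c2ccccc2)c1C=C(Br)Br
F6 | step 5 | [2-(bromoethynyl)-6-(4-methoxyphenyl)-3-methylphenyl](phenyl)methanone | Cc1ccc(-c2ccc(OC)cc2)c(C(=O)c2ccccc2)c1C#CBr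
F7 | step 7 | [2-ethynyl-6-(4-methoxyphenyl)-3-methylphenyl](4-methoxyphenyl)(phenyl)methanol (racemic) | Cc1ccc(-c2ccc(OC)cc2)c(C(O)(c2ccccc2)c2ccc(OC)cc2)c1C#C
F8 | step 8 | [6-(4-hydroxyphenyl)-2-[(4-hydroxyphenyl)ethynyl]-3-methylphenyl](phenyl)methanone | Cc1ccc(-c2ccc(O)cc2)c(C(=O)c2ccccc2)c1C#Cc1ccc(O)cc1
F9 | step 8 | [6-[4-[(tert-butyldimethylsilyl)oxy]phenyl]-2-[[4-[(tert-butyldimethylsilyl)oxy]phenyl]ethynyl]-3-methylphenyl](phenyl)methanone | Cc1ccc(-c2ccc(O[Si](C)(C)C(C)(C)C)cc2)c(C(=O)c2ccccc2)c1C#Cc1ccc(O[Si](C)(C)C(C)(C)C)cc1
F10 | step 8 | [4-[(tert-butyldimethylsilyl)oxy]phenyl]lithium | [Li]c1ccc(O[Si](C)(C)C(C)(C)C)cc1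
F11 | step 8 | [6-[4-[(tert-butyldimethylsilyl)oxy]phenyl]-2-[[4-[(tert-butyldimethylsilyl)oxy]phenyl]ethynyl]-3-methylphenyl][4-[(tert-butyldimethylsilyl)oxy]phenyl](phenyl)methanol (racemic) | Cc1ccc(-c2ccc(O[Si](C)(C)C(C)(C)C)cc2)c(C(O)(c2ccccc2)c2ccc(O[Si](C)(C)C(C)(C)C)cc2)c1C#Cc1ccc(O[Si](C)(C)C(C)(C)C)cc1
A1 | alternative 1 | methyl 3-oxopentanoate | CCC(=O)CC(=O)OC
A2 | alternative 1 | 4-methoxycinnamaldehyde, (E)-3-(4-methoxyphenyl)prop-2-enal | COc1ccc(/C=C/C=O)cc1
A3 | alternative 1 | rac-methyl trans-6-(4-methoxyphenyl)-3-methyl-2-oxocyclohex-3-ene-1-carboxylate (one enantiomer drawn) | COC(=O)[C@@H]1C(=O)C(C)=CC[C@H]1c1ccc(OC)cc1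
A4 | alternative 1 | methyl 2-hydroxy-6-(4-methoxyphenyl)-3-methylbenzoate | COC(=O)c1c(O)c(C)ccc1-c1ccc(OC)cc1
A5 | alternative 2 | 6-(4-methoxyphenyl)-3-methyl-2H-pyran-2-one | Cc1ccc(-c2ccc(OC)cc2)oc1=O
A6 | alternative 2 | 5-(4-methoxyphenyl)-1-phenylpenta-2,4-diyn-1-one | COc1ccc(C#CC#CC(=O)c2ccccc2)cc1
A7 | alternative 2 | [6-(4-methoxyphenyl)-2-[(4-methoxyphenyl)ethynyl]-3-methylphenyl](phenyl)methanone (identical with 12) | Cc1ccc(-c2ccc(OC)cc2)c(C(=O)c2ccccc2)c1C#Cc1ccc(OC)cc1
A8 | alternative 3 | 3-[1-(4-methoxyphenyl)ethenyl]-4-(prop-1-en-2-yl)furan-2(5H)-one | C=C(C)C1=C(C(=C)c2ccc(OC)cc2)C(=O)OC1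
A9 | alternative 3 | 7-(4-methoxyphenyl)-4-methyl-5,6-dihydroisobenzofuran-1(3H)-one | CC1=C2COC(=O)C2=C(c2ccc(OC)cc2)CC1
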